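Every target formed sets one acid free, and that acid stays in the flask either free or on a nucleophile, so [acid set free] + [protonated nucleophile] = [target] holds throughout.

common to all: time 5.0 d

| flask | electrophile | nucleophile | temperature | remark |
|---|---|---|---|---|
| elm | 20 mM | 21.0 mM (in portions, 3, over 4.0 d) | 5 °C | first portion at the start, last at 4.0 d |
| ash | 20 mM (fed, over 4.0 d) | 21.0 mM |  | the addition at −25 °C, then warmed to 5 °C; the feed brings no volume worth counting |
| oak | 20 mM (fed, over 4.0 d) | 21.0 mM | 5 °C | all else is in the flask from the start; the feed brings no volume worth counting |
| cedar | 20 mM | 21.0 mM (fed, over 4.0 d) | 5 °C | all else is in the flask from the start; the feed brings no volume worth counting |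
| alder | 20 mM | 21.0 mM (fed, over 10 h) | 5 °C | all else is in the flask from the start; the feed brings no volume worth counting |

    nucleophile + acid set free ⇌ protonated nucleophile, settled at all times (K1 = 22000 L mol⁻¹, ΔH1 = −38.0 kJ mol⁻¹)
    electrophile + nucleophile → acid set free + target (k2 = 0.0013 L mol⁻¹ s⁻¹, Ea2 = 62.0 kJ mol⁻¹)
    (constants at 5 °C)

- the constants hold at 5 °C; other temperatures follow from the activation energies and enthalpies

1. the best flask by amount of target, in percent of the electrophile charged; "all alike" if 1.5 percentage points covers them all (elm / ash / oak / cedar / alder / all alike)
2. amount of target at the end, in percent of the electrophile charged, elm
3. amount of target at the end, in percent of the electrophile charged, ash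
4. amount of target at the end, in percent of the electrophile charged, oak
5. amount of target at the end, in percent of the electrophile charged, cedar
6. amount of target at the end, in percent of the electrophile charged, alder

Follow one freed acid to its fork: it stays free or sits on a nucleophile, and the odds for sitting are the equilibrium constant times [nucleophile] to one. This reckoning starts there. At 5 °C and the full charge the odds are 462 to one, and at that temperature they stay above even until [nucleophile] has sunk to 0.216 % of its charge. So while those odds stand high, each target costs two nucleophiles, one built in and one protonated, and the nucleophile, though charged above the electrophile, acts as the limiting reagent. That gives 52.5 %: the half-charge ceiling, the target standing when half of the nucleophile charge has become target and the other half is protonated, counted on the electrophile charged. Elm, ash, oak, cedar and alder share these charges, and the number holds no clock and no dosing, so taken by itself it says "all alike". A spread beyond 1.5 percentage points would show that one number is not enough.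

The forecast goes further than this reckoning. It starts from the same fork, “Each turnover frees an acid that locks up a second nucleophile”, but it ranks the flasks: elm 53 %, ash 51 %, oak 54.5 %, cedar 53.5 %, alder 58 %, with alder best.

At 5.0 d the simulation gives elm 51.9 %, ash 50.3 %, oak 54.7 %, cedar 53.4 % and alder 57.6 %, each inside the forecast's range, with alder best. The spread is 7.3 points against a margin of 1.5 points, running from 2.2 points below the ceiling in ash to 5.1 points above it in alder.

The ceiling is not a stop, and neither alder nor ash has come to rest at 5.0 d. Left to 50.0 d, alder holds 70.6 % target and ash 70.0 %, so the gap between them goes from 7.3 points to 0.60 points. By then alder has [acid set free] at 7.27 mM and [protonated nucleophile] at 6.84 mM, with [nucleophile] at 0.204 % of its charge, close to the even-odds share reckoned above, and 29.4 % of the electrophile is still present.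

For alder with 8.4 mM of nucleophile, the ceiling gives 21.0 %. The computed flask holds 25.7 % target with 74.3 % of electrophile still present, 4.7 points above that ceiling.

(Its constants stand for no real mixture; what happens was integrated by code.)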